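## Structural features

The target is a 2,3,4,7-tetrahydrooxepine (ring atoms O1, C2, C3, C4, C5, C6, C7) whose only ring unsaturation is the trisubstituted C5=C6 olefin, so that C7 is an allylic ether methylene. C2 is the single stereocentre: a fully substituted (R)-configured carbon carrying the ring oxygen, a free carboxyl group (C8), the ring methylene C3 and an exocyclic methylene (C9) that leads to the ketone carbon C10 of a 2,5-dihydroxyphenyl ketone. With no neighbouring stereocentre, only absolute control is at stake. C6 carries a five-carbon chain ending in an (E)-configured 2-methylallylic alcohol. The ring oxygen on C2 is β to the C10 ketone, so any base able to enolise C9 can expel O1 (retro-oxa-Michael opening to an aroylacrylate) and reclosure would scramble C2; the hydroquinone is air-sensitive, above all as its phenoxide, and the two allylic C–O bonds restrict the use of strong acid and exclude allylic esters wherever zerovalent palladium is used. The real difficulty is twofold: a tetrasubstituted ether stereocentre inside a seven-membered ring, and the attachment of an electron-rich aryl ketone two atoms away from it without exposing the β-alkoxy ketone to base. The key step exploits the 1,2-relationship on the arene between the C10 acyl carbon and a phenolic oxygen, with the second oxygen para to that phenol: this is the pattern left when the O–C(acyl) bond of the C9–C10 acetic acid arm is inserted across the two carbons of a 4-oxygenated aryne.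

## Logic of the disconnections

32 from 31. The aryl O–CH2 acetal bond and the side-chain O–Si bond are cut last. Both respond to dilute aqueous acid, so the hydroquinone and the allylic alcohol appear only in a base-free, oxygen-free medium in which neither quinone formation nor E1cB opening of the ring can start. The forward step must be mild enough to spare the allylic alcohol, the allylic ether O1–C7 and the free acid.

31 from 30. The aryl C–H bond is traded for C–Br and the carboxyl O–H for an O–allyl bond. One zerovalent palladium/formate treatment removes both: the bromine is needed only as the regiochemical control element of the aryne step, and an allyl ester avoids a late hydrolysis of a hindered ester beside the base-sensitive β-alkoxy ketone. This choice excludes an allylic ester on the side-chain oxygen, which the same catalyst would ionise and reduce, so that oxygen is a silyl ether from 3 onwards.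

30 from 19 and 27. The C10–aryl bond and the neighbouring aryl C–O bond are cut together. This removes the whole arene at once and leaves an aliphatic acetic acid arm on the finished ring, so the β-alkoxy aryl ketone exists for only two further steps. The forward step must place oxygen on the aryne carbon remote from bromine, must let the aryl anion capture the acyl group before it is protonated or loses bromide, and must be quenched before the phenoxide can open the ring.

27 from 20 through 25, 22 and 21. The aryl O–S, aryl C–Si, O–CH2 and O–carbamoyl bonds are cut in turn. A carbamate on the oxygen remote from bromine differentiates the two hydroxyls, directs metalation to the carbon between itself and bromine, and is exchanged for triflate in one flask. The demands are a site-selective carbamoylation of 20 and a lithium amide metalation that leaves the C–Br bond alone.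

19 from 18. The acyl C–O bond is traced back to the C–S bond of a thioester, the form in which the aldol donor delivers C9–C10. The hydrolysis has to proceed without enolising C9, hence thiophilic metal assistance and not hydroxide.

18 from 17 and 17 from 16. The ring bond C6–C7 is cut, then the O–CH2 bond of the acetal that supplies C7. This turns the seven-membered ring into an open chain whose C6 carries silicon; the tertiary hydroxyl on C2 becomes the anchor for a one-carbon electrophile. The forward closure needs attack through the silicon-bearing carbon and a vinylsilane geometry with silicon cis to the tether.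

16 from 12 and 14 (14 from 13). The C2–C9 bond is cut as an aldol between a keto ester and a thioacetate enol equivalent. This is the only stereogenic step; it reduces the problem to an achiral α-keto ester and asks the chiral copper catalyst for face selectivity at a ketone flanked by an ester and a primary alkyl chain.

12 from 9 and 10 (9 from 8). The C2–C3 bond is cut between an oxalate diester and a homoallylic organomagnesium reagent. The gain is a two-carbon electrophile bought with the ester in place; the demand is mono-addition at low temperature.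

8 from 6 and 3 through 7. The bond between C6 and the first carbon of the side chain is cut as an sp2–sp3 cross-coupling. The side chain and the silylated four-carbon unit are thereby made separately, and the coupling must retain the olefin geometry of 6.

6 from 4, and 3 from 2 from 1. The C6–I and C5–H bonds go back to a silylalkyne by syn hydrometalation; the side-chain O–Si and allylic C–O bonds go back to a gem-dimethyl olefin. Both sequences start from bought materials; the demands are regio- and stereocontrol in the hydroalumination and E-selective allylic oxidation.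

## Other disconnections considered

Alternative 1: The oxepine would be reached from a six-membered enol ether. The cut is the C5–C7 bond shared by the pyran and cyclopropane rings of A2, the dibromocarbene adduct of dihydropyran A1. In the forward sense a silver salt assists departure of one bromide, the cyclopropane opens, and methanol traps the oxocarbenium ion at C7 to give bromo acetal A3. In its favour, six-membered enol ethers are easy to assemble, ring expansion of alkoxy-substituted dibromocyclopropanes is an established answer to ring size with no ambiguity about which bond opens, and the C6 vinyl bromide is a handle for late attachment of the side chain. Against it here, A3 still lacks the side chain and carries a C7 methoxy group, so a cross-coupling and a reductive removal of the acetal must follow, the latter with 1,2- against 1,4-delivery of hydride to be controlled. Dibromocarbene is made under strongly basic conditions that the β-alkoxy aryl ketone of A1 is unlikely to tolerate, the tert-butyl ester needs strong acid at the end beside the allylic alcohol, and the step does not say how C2 is set. On structure it solves ring size where the chosen plan solves the aryl ketone. On mechanism the ring expansion is the equal of the vinylsilane closure of step 10, and in regiochemistry of ring formation arguably the better. On step economy it is inferior, since three to four operations follow the key step with the fragile ketone present throughout.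

Alternative 2: The cut is C6–C7, as in step 10 of the chosen route, but with the arene already in place. SnCl4 would ionise the acetal of A5, the silicon-bearing carbon C6 would attack the resulting O1=C7 oxocarbenium ion, and loss of silicon would give A6. A5 would come from a copper–bis(oxazoline) aldol in which the donor is aryl ketone enol silane A4. In its favour, the ring-forming event is identical to that of the chosen route, so on that point the two are equal. Because the aryl ketone arrives with the aldol donor, the thioester hydrolysis, the four-step aryne precursor, the insertion and the debromination all disappear: in step count and convergence this alternative is clearly the better. Against it here, acetal installation on the tertiary aldol and the Lewis acid ionisation must be carried out on a β-oxygenated aryl ketone (retro-aldol cleavage, chelation of the Lewis acid, loss of aryl silyl ethers, and the electron-rich arene as a competing π-nucleophile). The selectivity of the aldol with a hindered ortho-silyloxy enol silane is untested, and the end game needs nucleophilic cleavage of a methyl ester and fluoride cleavage of three silyl ethers, both of which create basic species next to the β-alkoxy ketone. The chosen plan keeps that ketone out of every Lewis acid and base step and creates it two steps from the end, at the price of about five more steps.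

Alternative 3: The cut is O1–C2. A chiral bifunctional base and hydrogen-bond donor would make the C7 hydroxyl of acyclic A7 add to the β-carbon of its aroylacrylate, closing the ring and setting C2 in one step to give A8. In its favour, this is the most convergent and the shortest plan, it mirrors the likely biogenesis, and it needs no bromine, no aryne and no late ester exchange; in step economy and ideality it is the better of the two. Against it here, the closure forms a seven-membered ring by attack on a fully substituted β-carbon, the oxa-Michael addition is reversible so the product can racemise through the channel that formed it, a primary allylic alcohol is a weak nucleophile, and enantiofacial control of a trisubstituted acceptor in a medium-ring closure has no close precedent. On structure the alternative addresses ring and stereocentre together, which the chosen plan does in two separate steps (8 and 10). On mechanism the chosen plan sets C2 by an irreversible C–C bond formation of a well-precedented type, whereas the alternative relies on a thermodynamically marginal equilibrium.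

Key step: step 16

Assumption: the facial sense of the copper–bis(oxazoline) aldol is taken to follow the pyruvate model, in which the (S,S)-tert-butyl ligand directs attack to the si face; the (R,R)-ligand is therefore written for the (R)-carbinol, and the ligand enantiomer would be exchanged should the sense prove opposite.

## Route

Step 1
Reactants: 1 5-bromo-2-methylpent-2-ene
Product: 2 (2E)-5-bromo-2-methylpent-2-en-1-ol
Conditions: SeO2 (0.3 equiv), t-BuOOH (2.5 equiv), salicylic acid (0.1 equiv), CH2Cl2, 0 °C to rt
Reagents that add atoms: tert-butyl hydroperoxide, CC(C)(C)OO (terminal oxygen source; the oxygen is relayed by selenium dioxide, O=[Se]=O)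
Why: Catalytic Riley allylic oxidation: ene reaction of SeO2 at the trisubstituted olefin and a 2,3-sigmatropic shift hydroxylate the methyl group trans to the chain, which fixes the E-allylic alcohol; the primary bromide is inert and the reaction is stopped before the enal accumulates.

Step 2
Reactants: 2 (2E)-5-bromo-2-methylpent-2-en-1-ol
Product: 3 tert-butyl{[(2E)-5-bromo-2-methylpent-2-en-1-yl]oxy}dimethylsilane
Conditions: t-BuMe2SiCl, imidazole, CH2Cl2, 0 °C to rt
Reagents that add atoms: tert-butyldimethylsilyl chloride, CC(C)(C)[Si](C)(C)Cl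
Why: Routine silylation of a primary alcohol; unlike an allylic ester, the silyl ether is not ionised by zerovalent palladium in steps 4 and 17 and is lost together with the aryl acetal in the final acid step.

Step 3
Reactants: 4 4-(trimethylsilyl)but-3-yn-1-ol
Product: 6 (3E)-4-iodo-4-(trimethylsilyl)but-3-en-1-ol, via alkenylalane 5 (not isolated)
Conditions: i-Bu2AlH (2.3 equiv), Et2O, 0 °C to 35 °C; then I2 (1.3 equiv), THF, −78 °C to 0 °C; aq. Na2S2O3, Rochelle salt
Reagents that add atoms: diiodine, [I][I]
Why: Syn hydroalumination of the 1-silylalkyne places aluminium on the silicon-bearing carbon (the ether solvent prevents isomerisation of the alkenylalane), and iodinolysis of the C–Al bond proceeds with retention, so silicon ends cis to the carbinol chain as the later endocyclic closure requires.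

Step 4
Reactants: 3 tert-butyl{[(2E)-5-bromo-2-methylpent-2-en-1-yl]oxy}dimethylsilane; 6 (3E)-4-iodo-4-(trimethylsilyl)but-3-en-1-ol
Product: 8 (3Z,7E)-9-[(tert-butyldimethylsilyl)oxy]-8-methyl-4-(trimethylsilyl)nona-3,7-dien-1-ol, via alkylzinc bromide 7 (not isolated)
Conditions: 3 (1.6 equiv), Zn dust, LiCl, I2 (cat.), THF, 50 °C; then 6, PdCl2(dppf) (3 mol %), THF, 45 °C
Reagents that add atoms: none
Why: Lithium chloride-assisted zinc insertion into the primary bromide followed by Negishi sp3–sp2 coupling, which retains the geometry of the alkenyl iodide; the alkylzinc halide tolerates the silyl ether and, used in excess, the free hydroxyl, and the wide-bite-angle ligand suppresses β-hydride elimination.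

Step 5
Reactants: 8 (3Z,7E)-9-[(tert-butyldimethylsilyl)oxy]-8-methyl-4-(trimethylsilyl)nona-3,7-dien-1-ol
Product: 9 {[(2E,6Z)-9-bromo-2-methyl-6-(trimethylsilyl)nona-2,6-dien-1-yl]oxy}(tert-butyl)dimethylsilane
Conditions: CBr4, PPh3, CH2Cl2, 0 °C
Reagents that add atoms: carbon tetrabromide, BrC(Br)(Br)Br
Why: Appel bromination of the primary alcohol under neutral conditions; no electrophilic halogen or strong acid is present, so the vinylsilane and the silyl ether are not touched.

Step 6
Reactants: 9 {[(2E,6Z)-9-bromo-2-methyl-6-(trimethylsilyl)nona-2,6-dien-1-yl]oxy}(tert-butyl)dimethylsilane; 10 di(prop-2-en-1-yl) oxalate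
Product: 12 prop-2-en-1-yl (5Z,9E)-11-[(tert-butyldimethylsilyl)oxy]-10-methyl-2-oxo-6-(trimethylsilyl)undeca-5,9-dienoate, via Grignard reagent 11 (not isolated)
Conditions: Mg, THF, rt; then added to 10 (3 equiv), THF, −78 °C; aq. NH4Cl at −78 °C
Reagents that add atoms: none
Why: Grignard mono-addition to an oxalate diester: the chelated tetrahedral magnesium alkoxide survives at −78 °C until the quench, and inverse addition to excess oxalate suppresses a second addition, so the α-keto ester is released with the allyl ester already in place.

Step 7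
Reactants: 13 S-tert-butyl ethanethioate
Product: 14 {[1-(tert-butylsulfanyl)ethenyl]oxy}trimethylsilane
Conditions: LiN(i-Pr)2, THF, −78 °C; Me3SiCl
Reagents that add atoms: chlorotrimethylsilane, C[Si](C)(C)Cl
Why: Kinetic enolisation of the thioester and O-silylation give the silyl ketene thioacetal, the donor class on which the catalytic aldol of step 8 is best established.

Step 8
Reactants: 12 prop-2-en-1-yl (5Z,9E)-11-[(tert-butyldimethylsilyl)oxy]-10-methyl-2-oxo-6-(trimethylsilyl)undeca-5,9-dienoate; 14 {[1-(tert-butylsulfanyl)ethenyl]oxy}trimethylsilane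
Product: 16 prop-2-en-1-yl (2R,5Z,9E)-2-[2-(tert-butylsulfanyl)-2-oxoethyl]-11-[(tert-butyldimethylsilyl)oxy]-2-hydroxy-10-methyl-6-(trimethylsilyl)undeca-5,9-dienoate, via trimethylsilyl ether 15 (not isolated)
Conditions: Cu(OTf)2 (10 mol %), 2,2'-(propane-2,2-diyl)bis[(4R)-4-tert-butyl-4,5-dihydrooxazole] (11 mol %), THF, −78 °C; then PPTS, MeOH, 0 °C
Reagents that add atoms: none
Why: Enantioselective Mukaiyama aldol: the α-keto ester chelates the square-planar divalent copper centre through both carbonyl groups, the tert-butyl groups of the ligand screen one face, and the ketene thioacetal adds to the open re face to set the (R)-carbinol at C2 under ligand control; buffered methanolysis removes the tertiary trimethylsilyl group and spares the primary silyl ether.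

Step 9
Reactants: 16 prop-2-en-1-yl (2R,5Z,9E)-2-[2-(tert-butylsulfanyl)-2-oxoethyl]-11-[(tert-butyldimethylsilyl)oxy]-2-hydroxy-10-methyl-6-(trimethylsilyl)undeca-5,9-dienoate
Product: 17 prop-2-en-1-yl (2R,5Z,9E)-2-[2-(tert-butylsulfanyl)-2-oxoethyl]-11-[(tert-butyldimethylsilyl)oxy]-2-(methoxymethoxy)-10-methyl-6-(trimethylsilyl)undeca-5,9-dienoate
Conditions: MeOCH2Cl (5 equiv), i-Pr2NEt (8 equiv), 1,2-dichloroethane, 50 °C
Reagents that add atoms: chloromethyl methyl ether, COCCl
Why: Alkylation of the hindered tertiary hydroxyl by a highly reactive α-chloro ether; the amine base is too weak to trigger retro-aldol cleavage of the β-hydroxy thioester, and the acetal carbon introduced here becomes C7.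

Step 10
Reactants: 17 prop-2-en-1-yl (2R,5Z,9E)-2-[2-(tert-butylsulfanyl)-2-oxoethyl]-11-[(tert-butyldimethylsilyl)oxy]-2-(methoxymethoxy)-10-methyl-6-(trimethylsilyl)undeca-5,9-dienoate
Product: 18 prop-2-en-1-yl (2R)-2-[2-(tert-butylsulfanyl)-2-oxoethyl]-6-[(3E)-5-{(tert-butyldimethylsilyl)oxy}-4-methylpent-3-en-1-yl]-2,3,4,7-tetrahydrooxepine-2-carboxylate
Conditions: SnCl4 (2.5 equiv), 2,6-di-tert-butyl-4-methylpyridine (0.5 equiv), CH2Cl2, −78 °C to −30 °C; aq. NaHCO3
Reagents that add atoms: none
Why: Vinylsilane-terminated oxocarbenium (Prins-type) cyclisation: SnCl4 removes methoxide from the acetal, the silicon-bearing carbon C6 attacks the O1=C7 cation in a 7-endo closure, and the β-silyl cation at C5 loses silicon to leave C5=C6; silicon cis to the tether makes the endocyclic mode possible, the hindered pyridine intercepts protons that would cause protodesilylation, and C2 is not involved.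

Step 11
Reactants: 18 prop-2-en-1-yl (2R)-2-[2-(tert-butylsulfanyl)-2-oxoethyl]-6-[(3E)-5-{(tert-butyldimethylsilyl)oxy}-4-methylpent-3-en-1-yl]-2,3,4,7-tetrahydrooxepine-2-carboxylate
Product: 19 {(2R)-6-[(3E)-5-{(tert-butyldimethylsilyl)oxy}-4-methylpent-3-en-1-yl]-2-[(prop-2-en-1-yloxy)carbonyl]-2,3,4,7-tetrahydrooxepin-2-yl}acetic acid
Conditions: AgOCOCF3 (3 equiv), Na2HPO4, THF/H2O (4:1), 45 °C
Reagents that add atoms: water, O
Why: Thiophilic activation of the S-tert-butyl thioester by monovalent silver lets water acylate under buffered, near-neutral conditions; C9 is never enolised, so the ring oxygen is not expelled, and the allyl ester and silyl ether are left alone.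

Step 12
Reactants: 20 2-bromobenzene-1,4-diol
Product: 21 3-bromo-4-hydroxyphenyl propan-2-ylcarbamate
Conditions: i-PrNCO (1.0 equiv), Et3N (0.1 equiv), CH2Cl2, 0 °C to rt
Reagents that add atoms: isopropyl isocyanate, CC(C)N=C=O
Why: Amine-catalysed carbamoylation should favour the hydroxyl remote from bromine, which is the less hindered and the less acidic one; a carbamate on the ortho-bromo oxygen would also be the more prone to revert, so equilibration works in the same direction.

Step 13
Reactants: 21 3-bromo-4-hydroxyphenyl propan-2-ylcarbamate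
Product: 22 3-bromo-4-(methoxymethoxy)phenyl propan-2-ylcarbamate
Conditions: MeOCH2Cl, i-Pr2NEt, CH2Cl2, 0 °C to rt
Reagents that add atoms: chloromethyl methyl ether, COCCl
Why: O-alkylation of the remaining phenol; the acetal survives lithium amide, fluoride and palladium, and is cleaved by the acid that ends the route.

Step 14
Reactants: 22 3-bromo-4-(methoxymethoxy)phenyl propan-2-ylcarbamate
Product: 25 3-bromo-4-(methoxymethoxy)-2-(trimethylsilyl)phenyl propan-2-ylcarbamate, via N-silyl carbamate 23 (not isolated), via N,2-bis(trimethylsilyl) carbamate 24 (not isolated)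
Conditions: Me3SiOTf (1.1 equiv), TMEDA (1.2 equiv), Et2O, 0 °C to rt; then Me3SiCl (3 equiv), LiN(i-Pr)2 (2.2 equiv), THF, −78 °C; aq. NH4Cl
Reagents that add atoms: chlorotrimethylsilane, C[Si](C)(C)Cl
Why: Directed ortho-metalation with in situ silyl trapping: N-silylation masks the carbamate N–H, the lithium amide removes the proton flanked by the carbamate oxygen and bromine (the most acidic site) without bromine–lithium exchange, and chlorosilane already present captures the aryllithium before it can lose lithium bromide or rearrange.

Step 15
Reactants: 25 3-bromo-4-(methoxymethoxy)-2-(trimethylsilyl)phenyl propan-2-ylcarbamate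
Product: 27 3-bromo-4-(methoxymethoxy)-2-(trimethylsilyl)phenyl trifluoromethanesulfonate, via silylphenol 26 (not isolated)
Conditions: DBU (1.5 equiv), Et2NH (1.2 equiv), MeCN, 40 °C; then PhNTf2 (1.5 equiv), rt
Reagents that add atoms: N-phenylbis(trifluoromethanesulfonimide), O=S(=O)(N(c1ccccc1)S(=O)(=O)C(F)(F)F)C(F)(F)F
Why: Base-induced E1cB loss of isopropyl isocyanate (captured by diethylamine as a urea) frees the hindered phenoxide, which is triflated in the same flask; no fluoride is present, so the silyl group stays on carbon.

Step 16
Reactants: 19 {(2R)-6-[(3E)-5-{(tert-butyldimethylsilyl)oxy}-4-methylpent-3-en-1-yl]-2-[(prop-2-en-1-yloxy)carbonyl]-2,3,4,7-tetrahydrooxepin-2-yl}acetic acid; 27 3-bromo-4-(methoxymethoxy)-2-(trimethylsilyl)phenyl trifluoromethanesulfonate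
Product: 30 prop-2-en-1-yl (2R)-2-{2-[2-bromo-6-hydroxy-3-(methoxymethoxy)phenyl]-2-oxoethyl}-6-[(3E)-5-{(tert-butyldimethylsilyl)oxy}-4-methylpent-3-en-1-yl]-2,3,4,7-tetrahydrooxepine-2-carboxylate, via potassium carboxylate 28 (not isolated), via 3-bromo-4-(methoxymethoxy)benzyne 29 (not isolated)
Conditions: KH (1.0 equiv), THF, 0 °C; then CsF (3 equiv), 18-crown-6 (3 equiv), 27 (1.4 equiv, added over 3 h), THF, 40 °C; AcOH (3 equiv), 0 °C
Reagents that add atoms: none
Why: Fluoride attacks the silicon of 27 and triflate, a far better leaving group than the flanking bromide, departs to give aryne 29. The bromine distorts the triple bond so that the remote aryne carbon is the more electrophilic and stabilises by induction the carbanion that develops beside it; the carboxylate oxygen of 28 therefore bonds to the carbon para to the acetal oxygen. The resulting aryl anion attacks the carbonyl of the aryl ester next to it, and opening of the strained four-membered alkoxide (an anionic Fries-type 1,3 oxygen-to-carbon acyl shift) places the C10 ketone and the phenoxide on adjacent carbons. The closest known reaction type is the fluoride-induced insertion of arynes into the O–C(acyl) bond of carboxylic acids, combined with the known remote addition of nucleophiles to 3-haloarynes. No ring is retained and no stereocentre is formed; C2 is a fully substituted bystander. Acyl capture has to outrun protonation of the aryl anion and loss of bromide from it, which is why every acidic proton is removed beforehand (pre-formed carboxylate, ethereal solvent, no bifluoride) and why the intramolecular four-atom path is preferred to the seven-atom path to the allyl ester. Slow addition of 27 keeps the aryne scarce so that the carboxylate and not the product phenoxide captures it, and the cold acetic acid quench protonates the phenoxide before it can start E1cB opening of the new β-alkoxy ketone.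

Step 17
Reactants: 30 prop-2-en-1-yl (2R)-2-{2-[2-bromo-6-hydroxy-3-(methoxymethoxy)phenyl]-2-oxoethyl}-6-[(3E)-5-{(tert-butyldimethylsilyl)oxy}-4-methylpent-3-en-1-yl]-2,3,4,7-tetrahydrooxepine-2-carboxylate
Product: 31 (2R)-6-[(3E)-5-{(tert-butyldimethylsilyl)oxy}-4-methylpent-3-en-1-yl]-2-{2-[2-hydroxy-5-(methoxymethoxy)phenyl]-2-oxoethyl}-2,3,4,7-tetrahydrooxepine-2-carboxylic acid
Conditions: Pd(OAc)2 (10 mol %), PPh3 (40 mol %), HCO2Na (5 equiv), DMF (degassed), 80 °C
Reagents that add atoms: none
Why: Zerovalent palladium formed in situ does two known jobs with formate as hydride donor: Tsuji–Trost ionisation of the allyl ester followed by reduction of the allyl fragment to propene, and oxidative addition into the ketone-activated C–Br bond followed by formate decarboxylation and C–H reductive elimination; the silyl ether and the ring allylic ether are poor leaving groups and are not ionised, and any transient O-allyl phenol is re-ionised and reduced in the same way.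

Step 18
Reactants: 31 (2R)-6-[(3E)-5-{(tert-butyldimethylsilyl)oxy}-4-methylpent-3-en-1-yl]-2-{2-[2-hydroxy-5-(methoxymethoxy)phenyl]-2-oxoethyl}-2,3,4,7-tetrahydrooxepine-2-carboxylic acid
Product: 32 (2R)-2-[2-(2,5-dihydroxyphenyl)-2-oxoethyl]-6-[(3E)-5-hydroxy-4-methylpent-3-en-1-yl]-2,3,4,7-tetrahydrooxepine-2-carboxylic acid
Conditions: 2 M aq. HCl/THF (1:3), argon, 30 °C
Reagents that add atoms: none
Why: Acid hydrolysis of the aryl acetal and of the primary silyl ether in one operation; without base the β-alkoxy ketone cannot open and the hydroquinone is not oxidised, without alcohol solvent the hindered acid is not esterified, and the dilute acid at low temperature should spare the allylic alcohol and the quaternary C2.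

## Compound list

1 | 5-bromo-2-methylpent-2-ene | CC(C)=CCCBr | starting material
2 | (2E)-5-bromo-2-methylpent-2-en-1-ol | C/C(=C\CCBr)CO | intermediate
3 | tert-butyl{[(2E)-5-bromo-2-methylpent-2-en-1-yl]oxy}dimethylsilane | C/C(=C\CCBr)CO[Si](C)(C)C(C)(C)C | intermediate
4 | 4-(trimethylsilyl)but-3-yn-1-ol | C[Si](C)(C)C#CCCO | starting material
5 | (Z)-alkenylalane: diisobutylaluminium alkoxide of 4-(diisobutylalumanyl)-4-(trimethylsilyl)but-3-en-1-ol, aluminium cis to H | CC(C)C[Al](CC(C)C)OCC/C=C(/[Al](CC(C)C)CC(C)C)[Si](C)(C)C | intermediate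
6 | (3E)-4-iodo-4-(trimethylsilyl)but-3-en-1-ol (silicon cis to the CH2CH2OH chain) | OCC/C=C(/I)[Si](C)(C)C | intermediate
7 | bromo{(3E)-5-[(tert-butyldimethylsilyl)oxy]-4-methylpent-3-en-1-yl}zinc | C/C(=C\CC[Zn]Br)CO[Si](C)(C)C(C)(C)C | intermediate
8 | (3Z,7E)-9-[(tert-butyldimethylsilyl)oxy]-8-methyl-4-(trimethylsilyl)nona-3,7-dien-1-ol | OCC/C=C(/CC/C=C(\C)CO[Si](C)(C)C(C)(C)C)[Si](C)(C)C | intermediate
9 | {[(2E,6Z)-9-bromo-2-methyl-6-(trimethylsilyl)nona-2,6-dien-1-yl]oxy}(tert-butyl)dimethylsilane | BrCC/C=C(/CC/C=C(\C)CO[Si](C)(C)C(C)(C)C)[Si](C)(C)C | intermediate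
10 | di(prop-2-en-1-yl) oxalate (diallyl oxalate) | C=CCOC(=O)C(=O)OCC=C | starting material
11 | bromo[(3Z,7E)-9-{(tert-butyldimethylsilyl)oxy}-8-methyl-4-(trimethylsilyl)nona-3,7-dien-1-yl]magnesium | Br[Mg]CC/C=C(/CC/C=C(\C)CO[Si](C)(C)C(C)(C)C)[Si](C)(C)C | intermediate
12 | prop-2-en-1-yl (5Z,9E)-11-[(tert-butyldimethylsilyl)oxy]-10-methyl-2-oxo-6-(trimethylsilyl)undeca-5,9-dienoate | C=CCOC(=O)C(=O)CC/C=C(/CC/C=C(\C)CO[Si](C)(C)C(C)(C)C)[Si](C)(C)C | intermediate
13 | S-tert-butyl ethanethioate | CC(=O)SC(C)(C)C | starting material
14 | {[1-(tert-butylsulfanyl)ethenyl]oxy}trimethylsilane | C=C(O[Si](C)(C)C)SC(C)(C)C | intermediate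
15 | trimethylsilyl ether of 16 at the C2 oxygen, (2R,5Z,9E) | C/C(=C\CC/C(=C/CC[C@@](CC(=O)SC(C)(C)C)(C(=O)OCC=C)O[Si](C)(C)C)[Si](C)(C)C)CO[Si](C)(C)C(C)(C)C | intermediate
16 | prop-2-en-1-yl (2R,5Z,9E)-2-[2-(tert-butylsulfanyl)-2-oxoethyl]-11-[(tert-butyldimethylsilyl)oxy]-2-hydroxy-10-methyl-6-(trimethylsilyl)undeca-5,9-dienoate | C/C(=C\CC/C(=C/CC[C@@](CC(=O)SC(C)(C)C)(C(=O)OCC=C)O)[Si](C)(C)C)CO[Si](C)(C)C(C)(C)C | intermediate
17 | prop-2-en-1-yl (2R,5Z,9E)-2-[2-(tert-butylsulfanyl)-2-oxoethyl]-11-[(tert-butyldimethylsilyl)oxy]-2-(methoxymethoxy)-10-methyl-6-(trimethylsilyl)undeca-5,9-dienoate | C/C(=C\CC/C(=C/CC[C@@](CC(=O)SC(C)(C)C)(C(=O)OCC=C)OCOC)[Si](C)(C)C)CO[Si](C)(C)C(C)(C)C | intermediate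
18 | prop-2-en-1-yl (2R)-2-[2-(tert-butylsulfanyl)-2-oxoethyl]-6-[(3E)-5-{(tert-butyldimethylsilyl)oxy}-4-methylpent-3-en-1-yl]-2,3,4,7-tetrahydrooxepine-2-carboxylate | C/C(=C\CCC1=CCC[C@@](CC(=O)SC(C)(C)C)(C(=O)OCC=C)OC1)CO[Si](C)(C)C(C)(C)C | intermediate
19 | {(2R)-6-[(3E)-5-{(tert-butyldimethylsilyl)oxy}-4-methylpent-3-en-1-yl]-2-[(prop-2-en-1-yloxy)carbonyl]-2,3,4,7-tetrahydrooxepin-2-yl}acetic acid | C/C(=C\CCC1=CCC[C@@](CC(=O)O)(C(=O)OCC=C)OC1)CO[Si](C)(C)C(C)(C)C | intermediate
20 | 2-bromobenzene-1,4-diol (bromohydroquinone) | Oc1ccc(O)c(Br)c1 | starting material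
21 | 3-bromo-4-hydroxyphenyl propan-2-ylcarbamate | CC(C)NC(=O)Oc1ccc(O)c(Br)c1 | intermediate
22 | 3-bromo-4-(methoxymethoxy)phenyl propan-2-ylcarbamate | CC(C)NC(=O)Oc1ccc(OCOC)c(Br)c1 | intermediate
23 | 3-bromo-4-(methoxymethoxy)phenyl propan-2-yl(trimethylsilyl)carbamate | CC(C)N(C(=O)Oc1ccc(OCOC)c(Br)c1)[Si](C)(C)C | intermediate
24 | 3-bromo-4-(methoxymethoxy)-2-(trimethylsilyl)phenyl propan-2-yl(trimethylsilyl)carbamate | CC(C)N(C(=O)Oc1ccc(OCOC)c(Br)c1[Si](C)(C)C)[Si](C)(C)C | intermediate
25 | 3-bromo-4-(methoxymethoxy)-2-(trimethylsilyl)phenyl propan-2-ylcarbamate | CC(C)NC(=O)Oc1ccc(OCOC)c(Br)c1[Si](C)(C)C | intermediate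
26 | 3-bromo-4-(methoxymethoxy)-2-(trimethylsilyl)phenol | COCOc1ccc(O)c([Si](C)(C)C)c1Br | intermediate
27 | 3-bromo-4-(methoxymethoxy)-2-(trimethylsilyl)phenyl trifluoromethanesulfonate | COCOc1ccc(OS(=O)(=O)C(F)(F)F)c([Si](C)(C)C)c1Br | intermediate
28 | potassium salt of acid 19 | C/C(=C\CCC1=CCC[C@@](CC(=O)[O-])(C(=O)OCC=C)OC1)CO[Si](C)(C)C(C)(C)C.[K+] | intermediate
29 | 3-bromo-4-(methoxymethoxy)benzyne (1-bromo-2-(methoxymethoxy)-5,6-didehydrobenzene) | COCOC1=C(Br)C#CC=C1 | intermediate
30 | prop-2-en-1-yl (2R)-2-{2-[2-bromo-6-hydroxy-3-(methoxymethoxy)phenyl]-2-oxoethyl}-6-[(3E)-5-{(tert-butyldimethylsilyl)oxy}-4-methylpent-3-en-1-yl]-2,3,4,7-tetrahydrooxepine-2-carboxylate | C/C(=C\CCC1=CCC[C@@](CC(=O)c2c(Br)c(OCOC)ccc2O)(C(=O)OCC=C)OC1)CO[Si](C)(C)C(C)(C)C | intermediate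
31 | (2R)-6-[(3E)-5-{(tert-butyldimethylsilyl)oxy}-4-methylpent-3-en-1-yl]-2-{2-[2-hydroxy-5-(methoxymethoxy)phenyl]-2-oxoethyl}-2,3,4,7-tetrahydrooxepine-2-carboxylic acid | C/C(=C\CCC1=CCC[C@@](CC(=O)c2cc(OCOC)ccc2O)(C(=O)O)OC1)CO[Si](C)(C)C(C)(C)C | intermediate
32 | (2R)-2-[2-(2,5-dihydroxyphenyl)-2-oxoethyl]-6-[(3E)-5-hydroxy-4-methylpent-3-en-1-yl]-2,3,4,7-tetrahydrooxepine-2-carboxylic acid | C/C(=C\CCC1=CCC[C@@](CC(=O)c2cc(O)ccc2O)(C(=O)O)OC1)CO | target

## Step count and least certain steps

Total: 18 steps. Longest linear sequence: 12 steps (from 1 through steps 1, 2, 4, 5, 6, 8, 9, 10, 11, 16, 17 and 18).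

Step 16 (key step). Most likely to go wrong:
- protonation of the aryl anion before the acyl shift, which would stop at simple O-arylation;
- loss of bromide from the ortho-bromoaryl anion, which would open a second aryne;
- fluoride cleavage of the side-chain silyl ether;
- arylation of the product phenoxide by excess aryne;
- E1cB opening of the β-alkoxy ketone if the phenoxide is left unquenched.

All stem from the lifetime and basicity of the anionic intermediates. The fallback sets out from 19 and returns to the route at 31. It makes the same two bonds stepwise by known chemistry. Iodination of 4-(methoxymethoxy)phenol with N-iodosuccinimide gives 2-iodo-4-(methoxymethoxy)phenol F1. Steglich esterification of 19 with it (carbodiimide, DMAP) gives the ortho-iodoaryl ester F2. Iodine–lithium exchange with n-BuLi at −100 °C triggers an anionic Fries rearrangement to the ortho-hydroxyaryl ketone allyl ester F3, which already lacks bromine. Deallylation with Pd(PPh3)4 and morpholine at room temperature then gives 31.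

Step 10. Most likely to go wrong: attack of the oxocarbenium ion through C5 and not through the hindered, fully substituted C6 (a 6-exo closure leading to a tertiary α-silyl cation), together with protodesilylation of the vinylsilane and Lewis acid cleavage of the silyl ether. The fallback closes the ring by olefin metathesis; it sets out from 10 and 3 and returns at 18.
- But-3-enylmagnesium bromide is added to 10 as in step 6 to give allyl 2-oxohex-5-enoate F4.
- The aldol of step 8 with 14 gives, through trimethylsilyl ether F5, the tertiary alcohol allyl (2R)-2-[2-(tert-butylsulfanyl)-2-oxoethyl]-2-hydroxyhex-5-enoate F6.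
- The Grignard reagent F7 made from 3 and magnesium is added across prop-2-yn-1-ol under CuI catalysis to give the 2-substituted allylic alcohol F8.
- Trichloroacetonitrile and DBU convert F8 into trichloroacetimidate F9.
- Acid-catalysed O-alkylation of F6 with F9 (catalytic TfOH, no base, hence no retro-aldol) gives diene ether F10.
- Ring-closing metathesis with the second-generation Hoveyda–Grubbs catalyst forms C5=C6 and returns 18; the allyl ester olefin can only lead to a strained eight-membered lactone and should exchange unproductively.

Step 12. Most likely to go wrong: carbamoylation of the wrong hydroxyl or of both, because the two phenols differ only modestly in hindrance and acidity. The fallback uses a silyl relay so that the carbamate is introduced on a mono-phenol; it sets out from 20 and returns at 22. Silylation with t-BuMe2SiCl and imidazole at 0 °C, which is more sensitive to hindrance, gives 2-bromo-4-[(tert-butyldimethylsilyl)oxy]phenol F11. Alkylation with chloromethyl methyl ether and i-Pr2NEt gives tert-butyl[3-bromo-4-(methoxymethoxy)phenoxy]dimethylsilane F12. Tetrabutylammonium fluoride frees 3-bromo-4-(methoxymethoxy)phenol F13, and isopropyl isocyanate with catalytic triethylamine gives 22.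

Step 17. Most likely to go wrong: slow oxidative addition at the doubly ortho-substituted bromide, palladium hydride-induced migration of the trisubstituted olefins, and base-induced opening of the β-alkoxy ketone during prolonged heating with formate. The fallback separates the two events and changes the mechanism of the debromination; it sets out from 30 and returns at 31. Pd(PPh3)4 and morpholine at room temperature remove only the allyl group and give (2R)-2-{2-[2-bromo-6-hydroxy-3-(methoxymethoxy)phenyl]-2-oxoethyl}-6-[(3E)-5-{(tert-butyldimethylsilyl)oxy}-4-methylpent-3-en-1-yl]-2,3,4,7-tetrahydrooxepine-2-carboxylic acid F14. Radical hydrodebromination with (Me3Si)3SiH and AIBN in toluene at 80 °C, a neutral medium, then gives 31.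

## Further compounds

F1 | step 16 | 2-iodo-4-(methoxymethoxy)phenol | COCOc1ccc(O)c(I)c1
F2 | step 16 | prop-2-en-1-yl (2R)-6-[(3E)-5-{(tert-butyldimethylsilyl)oxy}-4-methylpent-3-en-1-yl]-2-{2-[2-iodo-4-(methoxymethoxy)phenoxy]-2-oxoethyl}-2,3,4,7-tetrahydrooxepine-2-carboxylate | C/C(=C\CCC1=CCC[C@@](CC(=O)Oc2ccc(OCOC)cc2I)(C(=O)OCC=C)OC1)CO[Si](C)(C)C(C)(C)C
F3 | step 16 | prop-2-en-1-yl (2R)-6-[(3E)-5-{(tert-butyldimethylsilyl)oxy}-4-methylpent-3-en-1-yl]-2-{2-[2-hydroxy-5-(methoxymethoxy)phenyl]-2-oxoethyl}-2,3,4,7-tetrahydrooxepine-2-carboxylate | C/C(=C\CCC1=CCC[C@@](CC(=O)c2cc(OCOC)ccc2O)(C(=O)OCC=C)OC1)CO[Si](C)(C)C(C)(C)C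
F4 | step 10 | prop-2-en-1-yl 2-oxohex-5-enoate | C=CCOC(=O)C(=O)CCC=C
F5 | step 10 | prop-2-en-1-yl (2R)-2-[2-(tert-butylsulfanyl)-2-oxoethyl]-2-[(trimethylsilyl)oxy]hex-5-enoate | C=CCC[C@@](CC(=O)SC(C)(C)C)(C(=O)OCC=C)O[Si](C)(C)C
F6 | step 10 | prop-2-en-1-yl (2R)-2-[2-(tert-butylsulfanyl)-2-oxoethyl]-2-hydroxyhex-5-enoate | C=CCC[C@@](CC(=O)SC(C)(C)C)(C(=O)OCC=C)O
F7 | step 10 | bromo{(3E)-5-[(tert-butyldimethylsilyl)oxy]-4-methylpent-3-en-1-yl}magnesium | C/C(=C\CC[Mg]Br)CO[Si](C)(C)C(C)(C)C
F8 | step 10 | (5E)-7-[(tert-butyldimethylsilyl)oxy]-6-methyl-2-methylidenehept-5-en-1-ol | OCC(=C)CC/C=C(\C)CO[Si](C)(C)C(C)(C)C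
F9 | step 10 | (5E)-7-[(tert-butyldimethylsilyl)oxy]-6-methyl-2-methylidenehept-5-en-1-yl 2,2,2-trichloroethanimidate | N=C(OCC(=C)CC/C=C(\C)CO[Si](C)(C)C(C)(C)C)C(Cl)(Cl)Cl
F10 | step 10 | prop-2-en-1-yl (2R)-2-[2-(tert-butylsulfanyl)-2-oxoethyl]-2-({(5E)-7-[(tert-butyldimethylsilyl)oxy]-6-methyl-2-methylidenehept-5-en-1-yl}oxy)hex-5-enoate | C=CCC[C@@](CC(=O)SC(C)(C)C)(C(=O)OCC=C)OCC(=C)CC/C=C(\C)CO[Si](C)(C)C(C)(C)C
F11 | step 12 | 2-bromo-4-[(tert-butyldimethylsilyl)oxy]phenol | Oc1ccc(O[Si](C)(C)C(C)(C)C)cc1Br
F12 | step 12 | tert-butyl[3-bromo-4-(methoxymethoxy)phenoxy]dimethylsilane | COCOc1ccc(O[Si](C)(C)C(C)(C)C)cc1Br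
F13 | step 12 | 3-bromo-4-(methoxymethoxy)phenol | COCOc1ccc(O)cc1Br
F14 | step 17 | (2R)-2-{2-[2-bromo-6-hydroxy-3-(methoxymethoxy)phenyl]-2-oxoethyl}-6-[(3E)-5-{(tert-butyldimethylsilyl)oxy}-4-methylpent-3-en-1-yl]-2,3,4,7-tetrahydrooxepine-2-carboxylic acid | C/C(=C\CCC1=CCC[C@@](CC(=O)c2c(Br)c(OCOC)ccc2O)(C(=O)O)OC1)CO[Si](C)(C)C(C)(C)C
A1 | alternative 1 | tert-butyl (2R)-2-{2-[2,5-bis(methoxymethoxy)phenyl]-2-oxoethyl}-3,4-dihydro-2H-pyran-2-carboxylate | C1=CCC[C@@](CC(=O)c2cc(OCOC)ccc2OCOC)(C(=O)OC(C)(C)C)O1
A2 | alternative 1 | tert-butyl (3R)-3-{2-[2,5-bis(methoxymethoxy)phenyl]-2-oxoethyl}-7,7-dibromo-2-oxabicyclo[4.1.0]heptane-3-carboxylate (ring-fusion isomers) | BrC1(Br)C2CC[C@@](CC(=O)c3cc(OCOC)ccc3OCOC)(C(=O)OC(C)(C)C)OC12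
A3 | alternative 1 | tert-butyl (2R)-2-{2-[2,5-bis(methoxymethoxy)phenyl]-2-oxoethyl}-6-bromo-7-methoxy-2,3,4,7-tetrahydrooxepine-2-carboxylate (acetal epimers) | BrC1=CCC[C@@](CC(=O)c2cc(OCOC)ccc2OCOC)(C(=O)OC(C)(C)C)OC1OC
A4 | alternative 2 | ({1-[2,5-bis(tert-butyldimethylsilyloxy)phenyl]ethenyl}oxy)trimethylsilane | C=C(O[Si](C)(C)C)c1cc(O[Si](C)(C)C(C)(C)C)ccc1O[Si](C)(C)C(C)(C)C
A5 | alternative 2 | methyl (2R,5Z,9E)-2-{2-[2,5-bis(tert-butyldimethylsilyloxy)phenyl]-2-oxoethyl}-11-[(tert-butyldimethylsilyl)oxy]-2-(methoxymethoxy)-10-methyl-6-(trimethylsilyl)undeca-5,9-dienoate | C/C(=C\CC/C(=C/CC[C@@](CC(=O)c1cc(O[Si](C)(C)C(C)(C)C)ccc1O[Si](C)(C)C(C)(C)C)(C(=O)OC)OCOC)[Si](C)(C)C)CO[Si](C)(C)C(C)(C)C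
A6 | alternative 2 | methyl (2R)-2-{2-[2,5-bis(tert-butyldimethylsilyloxy)phenyl]-2-oxoethyl}-6-[(3E)-5-{(tert-butyldimethylsilyl)oxy}-4-methylpent-3-en-1-yl]-2,3,4,7-tetrahydrooxepine-2-carboxylate | C/C(=C\CCC1=CCC[C@@](CC(=O)c2cc(O[Si](C)(C)C(C)(C)C)ccc2O[Si](C)(C)C(C)(C)C)(C(=O)OC)OC1)CO[Si](C)(C)C(C)(C)C
A7 | alternative 3 | tert-butyl (2E,5Z,9E)-2-{2-[2,5-bis(methoxymethoxy)phenyl]-2-oxoethylidene}-11-[(tert-butyldimethylsilyl)oxy]-6-(hydroxymethyl)-10-methylundeca-5,9-dienoate | C/C(=C\CC/C(CO)=C/CC/C(C(=O)OC(C)(C)C)=C\C(=O)c1cc(OCOC)ccc1OCOC)CO[Si](C)(C)C(C)(C)C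
A8 | alternative 3 | tert-butyl (2R)-2-{2-[2,5-bis(methoxymethoxy)phenyl]-2-oxoethyl}-6-[(3E)-5-{(tert-butyldimethylsilyl)oxy}-4-methylpent-3-en-1-yl]-2,3,4,7-tetrahydrooxepine-2-carboxylate | C/C(=C\CCC1=CCC[C@@](CC(=O)c2cc(OCOC)ccc2OCOC)(C(=O)OC(C)(C)C)OC1)CO[Si](C)(C)C(C)(C)C
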